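If the reagent is the limiting reagent, the noon flask needs one number: the reagent cover, the reagent charged over the substrate charged, 0.700. Read as a share of the substrate, it is the level at which the target should stop, 70.0%, if one reagent gives one target.

the same everywhere: free catalyst 0.2 mol%

|  | substrate | reagent | remark | time |
|---|---|---|---|---|
| noon | 2.1 M | 0.70 equiv | the very flask that is asked about, followed so far |  |
| spring | 1.1 M | 0.70 equiv | run made earlier |  |
| flask | 2.1 M | 0.700 equiv |  | 2.0 d |

| run | time / h | target / % | substrate / % |
|---|---|---|---|
| noon | 2.50 | 44.1 | 49.2 |
| noon | 8.00 | 69.3 | 11.0 |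
| noon | 15.0 | 70.4 | 4.7 |
| noon | 20.0 | 70.1 | 2.3 |
| noon | 30.0 | 71.0 | 0.7 |
| noon | 40.0 | 70.0 | 0.5 |
| noon | 50.0 | 70.8 | 0.2 |
| spring | 1.33 | 16.6 | 81.9 |
| spring | 3.00 | 33.3 | 62.0 |
| spring | 4.00 | 41.0 | 51.8 |
| spring | 6.00 | 52.8 | 35.7 |
| spring | 8.00 | 60.2 | 25.6 |
| spring | 10.0 | 64.8 | 19.1 |

(readings scatter by 0.5 percentage points)

- the volume of additions can be left aside
- the numbers in the tables scatter with a standard deviation of 0.5 percentage points

- amber: at 2.0 d add reagent, 50.0% of the amount charged, then wait 4.0 d
- violet: at 2.0 d take out 90% of the by-product then present, then wait 4.0 d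
- teal: change nothing and wait 4.0 d more
- ochre: at 2.0 d add free catalyst, 100% of the amount charged, then wait 4.0 d

- target, in percent of the substrate first charged, at 2.0 d
- the remedy with the largest gain of target, or "none" below 2 percentage points (amber / violet / teal / ochre / none)
- target present, in percent of the substrate first charged, after teal
- target present, in percent of the substrate first charged, after ochre

The noon readings test this. From 15.0 h to 50.0 h the substrate falls by 4.5 points, while the target moves by 0.4 points, which is about the scatter of 0.5 points. Its readings lie between 70.0% and 71.0%, so the lowest stands at the cover and none lies below it.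

But one number gives a ceiling, not a time. The spring flask has the same cover and stands at 64.8% after 10.0 h, below that ceiling. For the noon flask the time is no obstacle, as 2.0 d is longer than the 15.0 h it took to arrive.

So I commit to 70.0% at 2.0 d, with the same after waiting or more free catalyst. I expect no useful remedy: the last substrate reading, 0.2%, is less than the 2 points required.

The forecast gives 70.4%, 70.4% after teal, 70.4% after ochre, and best none, on the ground that “the reagent is used up”. It differs from my figure by less than the scatter.

The flask gives 70.0%, 70.0% after teal, 70.0% after ochre, and best none; amber gains 0.14 points.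

    substrate + by-product → side product (k = 3.10 × 10⁻⁵ M⁻¹ s⁻¹)
    substrate + free catalyst ⇌ catalyst intermediate A (K = 0.180 M⁻¹, k = 0.0260 M⁻¹ s⁻¹)
    reagent + catalyst intermediate A → catalyst intermediate B (k = 1.70 M⁻¹ s⁻¹)
    catalyst intermediate C → free catalyst + target (k = 0.0780 s⁻¹)
    catalyst intermediate B → by-product + catalyst intermediate C (k = 1.40 s⁻¹)

In the flask, reagent stood at 10.6% of its charge at 4.80 h, with target at 62.6%. By 24.0 h reagent stood at 0% and target at 70.0%, matching the cover, while substrate went on reacting with by-product, taking side product from 15.4% to 29.8% at 48.0 h. That late step held 0.177% of substrate still to take at 48.0 h, less than the 2 points required.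

A neighbour flask charged with 0.170 equiv of reagent has a cover of 17.0%, so I read its target there. The computed neighbour gives 17.0%, with reagent at 0% and substrate at 66.0%.

All runs are simulated with constants of no real substance, noise included.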